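## Analysis of the target

The target is a cembranolide: a fourteen-membered carbocycle (C1–C14) crossed by an ether oxygen between C3 and C13. It is best read as an oxane (O, C13, C14, C1, C2, C3) bridged 2,6 by the nine-carbon chain C4–C12, with an α-methylene-γ-butyrolactone (C15–C17) cis-fused on the oxane bond C1–C14. There are seven stereocentres: C1 (R), C3 (R), C4 (S), C8 (R), C12 (S), C13 (R) and C14 (S). On the oxane the two bridge bonds C3–C4 and C13–C12 are cis, and the lactone bonds C1–C15 and C14–O lie together on the opposite face. The tertiary carbinols C4 and C8 flank the Z alkene C6=C7 and are too far apart to relay stereochemistry to each other. Sensitive groups are the exo-methylene lactone (Michael acceptor, base-labile), the tertiary allylic alcohol at C8 (ionises under acid) and the Z alkene, which must survive a reduction elsewhere in the ring. The difficulty is to close a twelve-membered oxa-ring and an oxane carrying four contiguous stereocentres (C12, C13, C14, C1) while the two remote quaternary carbinols are set independently. The strategy rests on C13: it is bonded to the ring oxygen, to the methyl-branched C12 and to the oxygenated C14, which is the pattern left when an allyl group migrates from an ether oxygen to a neighbouring carbonyl-stabilised carbon.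

## Retrosynthetic reasoning

**Methylene and silyl groups.** Target 38 is traced to its bis-silyl ether 37 and then to the saturated lactone 34 by removing the exocyclic carbon C17. The Michael acceptor is therefore made last, and the two tertiary alcohols stay masked through all enolate chemistry.

**Lactone (C1–C15 and O–C14).** Lactone 34 is opened to keto ester 32 and then cut at C1–C15 to ketone 31. The cut is made there because the C14 carbonyl of 31 makes C1 the only readily enolisable methylene. Forward, the enolate must be alkylated on the face anti to the bridge, and the ketone must be reduced to the alcohol cis to the new arm.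

**C10=C11.** Ketone 31 comes from diene 30 by saturating only the alkene that the ring expansion leaves behind.

**Key disconnection (O–C13 and C12–C13).** In 30 both bonds to C13 are cut and the oxygen is reconnected to C10. This gives the nine-membered ene ether 28, which carries a propenyl group on C10 and a diazoketone chain on C3. Forward, a carbenoid at C13 is captured by the ring oxygen to give ylide 29, and a [2,3] shift of the propenyl unit forms the oxane and enlarges the nine-membered ring to the twelve-membered one. No other cut removes two rings and two stereocentres at once while leaving a medium ring whose Z alkene is fixed by ring size.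

**Diazoketone and C4 oxygen.** Diazoketone 28 is the one-carbon homologue of acid 26. Acid 26 and its C4 silyl ether are both unmasked from δ-lactone 23, in which C14 and O4 protect each other.

**Propenyl group (C11=C12).** The propenyl group of 23 is cut to aldehyde 22, and that is traced through alcohol 21 to PMB ether 20. The alkene is introduced only after the nine-membered ring exists. A propenyl group present earlier would be captured by the metathesis catalyst in a seven-membered ring closure.

**C6=C7.** Ring 20 is opened at its only ring alkene to diene 19. Forward this is a ring-closing metathesis of an allyl group on C4 and a vinyl group on C8.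

**C4 (C4–C5 and C4–CH3).** Lactone 19 is the oxidised form of diol 18. Its quaternary centre is dissected to lactol 17 and lactone 16 by removing a methyl and then an allyl carbanion equivalent from the C4 carbonyl. Methyl is added second so that chelation by the ether oxygen gives the 4S configuration.

**C3 (C2–C3).** Lactone 16 arises from imide 13 by hydroxylating the terminus of an allyl group (C2, C1, C14). Imide 13 is cut at C2–C3 to glycolyl imide 12, so an auxiliary-controlled enolate alkylation sets C3.

**Ether O–C3.** Imide 12 is traced through acid 10 and ester 9 to alcohol 8 by cutting the O–C3 bond. Forward this is a carbenoid O–H insertion of an unsubstituted two-carbon diazo ester. Putting the diazo group on this unit, and not on the C10 carbon, avoids a carbenoid with β-hydrogens and leaves no stereocentre to chance.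

**C10–O and the chiral pool.** Alcohol 8 is the mono-protected form of diol 6. Its C10 oxygen is removed via 5 to aldehyde 3, which is the ozonolysis product of silyl ether 2 of (R)-linalool (1). Linalool supplies C7–C11, the C8 stereocentre and the vinyl group.

## Alternatives that were turned down

**Alternative 1:** The oxane oxygen is taken out and C13–C14–C1–C2–C3 are treated as a carbocycle that is re-expanded later by Baeyer–Villiger oxygen insertion. The forward key step is the Dy(OTf)3-catalysed aqueous rearrangement of furylcarbinol A2 to the trans-4-hydroxy-5-alkylcyclopentenone A1. It proceeds by furan ring opening to a pentadienyl cation and conrotatory 4π closure, which makes C13–C14 and sets the trans relation of the C12-bearing arm and the C14 oxygen. In its favour, A2 is two steps from furfural and already carries C12 and C8, the step is catalytic, and the trans selectivity is mechanistically secure. On this point it is stronger than step 20, whose extension to a twelve-membered ring is untested. Against it, A1 contains none of the macrocycle. Peracid insertion on an enone competes with epoxidation and gives a lactone whose C3 carbonyl must still receive the quaternary C4 carbinol and be reduced to the 2,6-cis ether. C1 needs a separate conjugate addition, and the twelve-membered ring needs a later macrocyclisation and alkyne semi-reduction. The chosen route gives up the well-tried key step but forms both rings and both C13 bonds in one operation, after which only a routine lactone annulation remains.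

**Alternative 2:** The C1–C14 bond is cut and the ring is enlarged through oxygen to the seventeen-membered allyl propargyl ether A4. Deprotonation at the propargylic C14 with n-BuLi or a chiral lithium amide triggers a [2,3]-Wittig shift to the fourteen-membered propargylic alcohol A3. The step forms the carbocycle, sets C1 and C14 together and delivers all three acrylate carbons as an isopropenyl group. Here it is stronger than the chosen route, which adds C15–C17 in three steps after the key step. Its weakness for this target is that A3 has neither the ether bridge nor the C12 methyl group. The C12≡C13 alkyne must be turned into a methyl-bearing and an oxygen-bearing stereocentre by carbometalation and a transannular C3–O–C13 closure, and neither the regiochemistry nor the facial control of these is secured in a flexible fourteen-membered ring. The syn/anti outcome of the shift in a seventeen-membered ring is also uncertain, and allylic oxidation of the isopropenyl group comes late. The chosen route instead creates C12 and C13 in the same pericyclic event that closes the rings.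

**Alternative 3:** The lactone bonds C1–C15 and O–C14 are cut together, which leads to the cis-2,6-dihydropyran A6 with a C14=C1 alkene. Et3B/air initiates addition of an iodoacetate-derived carboxymethyl radical to C1, iodine is transferred to C14, and the carboxylate displaces it with inversion to give the cis-fused lactone A5. This builds the lactone in one step where the chosen route needs an alkylation and a reduction–lactonisation, so it is stronger on lactone economy. The cis-2,6-dihydropyran is also accessible by established chemistry. Against it, the radical has little reason to prefer C1 over C14 on an unactivated ring alkene. More seriously, the twelve-membered ring is still open: its closure must join the alkyne terminus to the neopentyl C5 next to the quaternary C4, or to a C5 aldehyde that then needs deoxygenation, and a Z-selective semi-reduction must follow. The chosen route has the macrocycle arise from a nine-membered ring in which the Z alkene is already fixed, and accepts a longer but conventional lactone endgame.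

Key step: step 20

## Route

Remark: cembrane numbering (C1–C14 ring carbons, C15–C17 lactone carbons) is used for every intermediate, and (R)-linalool is taken as enantiopure because its C8 centre is carried through unchanged. Hx stands for the (2R,4R)-1-(4-methoxybenzyloxy)-4-methyl-4-(triethylsilyloxy)hex-5-en-2-yl group, bonded through its C2 oxygen (O10 to C10). The trisubstituted alkene of A4 is taken as E.

Step 1
Reactants: 1 (R)-linalool
Product: 2 (R)-triethyl[(3,7-dimethylocta-1,6-dien-3-yl)oxy]silane
Conditions: TESOTf, 2,6-lutidine, CH2Cl2, −78 to 0 °C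
Reagents that add atoms: triethylsilyl trifluoromethanesulfonate CC[Si](CC)(CC)OS(=O)(=O)C(F)(F)F
Why: Silylation of a hindered tertiary alcohol with a silyl triflate; C8 (R) comes from the chiral pool, and the silyl ether prevents lactol formation and alkoxide chemistry at O8 in later steps.

Step 2
Reactants: 2 (R)-triethyl[(3,7-dimethylocta-1,6-dien-3-yl)oxy]silane
Product: 3 (R)-4-methyl-4-(triethylsilyloxy)hex-5-enal
Conditions: O3, CH2Cl2, −78 °C, Sudan Red 7B end-point; then PPh3, −78 °C to rt
Reagents that add atoms: ozone [O-][O+]=O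
Why: Chemoselective ozonolysis: the electron-rich trisubstituted alkene should react far faster than the vinyl group, which is deactivated by the allylic silyloxy group and shielded by the quaternary carbon; the dye marks the end-point.

Step 3
Reactants: 3 (R)-4-methyl-4-(triethylsilyloxy)hex-5-enal
Product: 5 (2R,4R)-4-methyl-2-(N-phenylaminooxy)-4-(triethylsilyloxy)hex-5-en-1-ol, via α-anilinooxy aldehyde 4 (not isolated)
Conditions: PhNO, L-proline (20 mol%), DMSO, rt; then NaBH4, EtOH, 0 °C
Reagents that add atoms: nitrosobenzene O=Nc1ccccc1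
Why: Proline-catalysed α-aminoxylation (O-selective nitroso aldol through the enamine); the carboxyl group of L-proline delivers nitrosobenzene to one enamine face and sets C10 as R under catalyst control. Reduction in the same flask prevents racemisation of the α-oxy aldehyde.

Step 4
Reactants: 5 (2R,4R)-4-methyl-2-(N-phenylaminooxy)-4-(triethylsilyloxy)hex-5-en-1-ol
Product: 6 (2R,4R)-4-methyl-4-(triethylsilyloxy)hex-5-ene-1,2-diol
Conditions: Zn, AcOH, EtOH, 0 °C to rt
Reagents that add atoms: none
Why: Reductive N–O cleavage of an O-alkyl-N-arylhydroxylamine by Zn in acetic acid; the alkene and the tertiary silyl ether are not affected.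

Step 5
Reactants: 6 (2R,4R)-4-methyl-4-(triethylsilyloxy)hex-5-ene-1,2-diol
Product: 8 (2R,4R)-1-(4-methoxybenzyloxy)-4-methyl-4-(triethylsilyloxy)hex-5-en-2-ol (Hx–OH), via stannylene acetal 7 (not isolated)
Conditions: Bu2SnO, toluene, reflux (Dean–Stark); then PMBCl, Bu4NI, toluene, 90 °C
Reagents that add atoms: 4-methoxybenzyl chloride COc1ccc(CCl)cc1
Why: Stannylene-acetal monoalkylation of a 1,2-diol: the primary oxygen of the tin acetal is the more nucleophilic, so the PMB ether forms at O11 and the C10 hydroxyl stays free.

Step 6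
Reactants: 8 Hx–OH
Product: 9 ethyl 2-(Hx-oxy)acetate
Conditions: N2CHCO2Et (slow addition), Rh2(OAc)4 (1 mol%), CH2Cl2, rt
Reagents that add atoms: ethyl diazoacetate CCOC(=O)C=[N+]=[N-]
Why: Rhodium-carbenoid O–H insertion forms the O–C3 bond of the future ring ether; the carbenoid has no β-hydrogen and creates no stereocentre. The neutral conditions avoid alkoxide-induced silyl migration from O8 to O10.

Step 7
Reactants: 9 ethyl 2-(Hx-oxy)acetate
Product: 10 2-(Hx-oxy)acetic acid
Conditions: LiOH·H2O, THF/H2O, 0 °C to rt; then aq HCl to pH 4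
Reagents that add atoms: lithium hydroxide [Li+].[OH-]
Why: Ester saponification; the PMB ether and the tertiary silyl ether are stable to aqueous hydroxide.

Step 8
Reactants: 10 2-(Hx-oxy)acetic acid
Product: 12 (S)-4-benzyl-3-[2-(Hx-oxy)acetyl]oxazolidin-2-one, via mixed pivalic anhydride 11 (not isolated)
Conditions: PivCl, Et3N, THF, −78 to 0 °C; then lithiated (S)-4-benzyloxazolidin-2-one (n-BuLi), THF, −78 to 0 °C
Reagents that add atoms: (S)-4-benzyloxazolidin-2-one O=C1N[C@@H](Cc2ccccc2)CO1
Why: N-acylation of the oxazolidinone auxiliary through the mixed anhydride; the lithiated auxiliary attacks the unhindered glycolyl carbonyl and not the pivaloyl one.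

Step 9
Reactants: 12 (S)-4-benzyl-3-[2-(Hx-oxy)acetyl]oxazolidin-2-one
Product: 13 (S)-4-benzyl-3-[(R)-2-(Hx-oxy)pent-4-enoyl]oxazolidin-2-one
Conditions: NaHMDS, THF, −78 °C; then allyl iodide, −78 to −45 °C
Reagents that add atoms: allyl iodide C=CCI
Why: Auxiliary-controlled glycolate alkylation: the chelated sodium Z-enolate is alkylated on the face away from the benzyl group, which sets C3 as R. The allyl group carries C2, C1 and C14.

Step 10
Reactants: 13 (S)-4-benzyl-3-[(R)-2-(Hx-oxy)pent-4-enoyl]oxazolidin-2-one
Product: 16 (R)-3-(Hx-oxy)tetrahydro-2H-pyran-2-one, via B-alkyl-9-BBN adduct 14 (not isolated), via δ-hydroxy imide 15 (not isolated)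
Conditions: 9-BBN, THF, 0 °C to rt; then NaOAc, 30% H2O2, 0 °C; then Et3N, DMAP (cat.), CH2Cl2, rt
Reagents that add atoms: hydrogen peroxide OO
Why: Anti-Markovnikov hydroboration–oxidation: 9-BBN should select the unhindered allyl terminus over the vinyl group on the quaternary silyloxy carbon. The δ-hydroxyl then displaces the oxazolidinone by lactonisation, which removes the auxiliary and gives a lactone ready for organometallic addition.

Step 11
Reactants: 16 (R)-3-(Hx-oxy)tetrahydro-2H-pyran-2-one
Product: 17 (3R)-2-allyl-3-(Hx-oxy)tetrahydro-2H-pyran-2-ol (anomer mixture)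
Conditions: CH2=CHCH2MgBr (1.1 equiv), THF, −78 °C; NH4Cl quench at −78 °C
Reagents that add atoms: allylmagnesium bromide C=CC[Mg]Br
Why: Mono-addition of a Grignard reagent to a δ-lactone: the magnesium lactolate is stable at −78 °C and does not release the ketone, so a second addition is avoided.

Step 12
Reactants: 17 (3R)-2-allyl-3-(Hx-oxy)tetrahydro-2H-pyran-2-ol
Product: 18 (4R,5S)-5-methyl-4-(Hx-oxy)oct-7-ene-1,5-diol
Conditions: MeMgBr (4 equiv), CH2Cl2/Et2O, −78 to −20 °C
Reagents that add atoms: methylmagnesium bromide C[Mg]Br
Why: Chelation-controlled Grignard addition (Cram chelate): the lactolate opens to the ketone, magnesium bridges the C4 carbonyl and the ether oxygen O3, and methyl adds on the face of the C3 hydrogen, anti to the C2 chain, to give C4 as S. Adding methyl after allyl, and not the reverse, is what gives this configuration.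

Step 13
Reactants: 18 (4R,5S)-5-methyl-4-(Hx-oxy)oct-7-ene-1,5-diol
Product: 19 (5R,6S)-6-allyl-6-methyl-5-(Hx-oxy)tetrahydro-2H-pyran-2-one
Conditions: TEMPO (20 mol%), PhI(OAc)2, CH2Cl2, rt
Reagents that add atoms: none
Why: Oxidative lactonisation of a 1,5-diol: the primary alcohol is oxidised to the aldehyde, which closes onto the tertiary C4 hydroxyl, and the lactol is oxidised further. C14 reaches the acid level and O4 is masked in the same step.

Step 14
Reactants: 19 (5R,6S)-6-allyl-6-methyl-5-(Hx-oxy)tetrahydro-2H-pyran-2-one
Product: 20 (3R,4S,8R,10R)-lactone-fused (Z)-oxonene: nine-membered ring O–C3–C4–C5–C6=C7–C8–C9–C10 fused at C3–C4 to the δ-lactone O4–C14(=O)–C1–C2; C4 methyl, C8 methyl and triethylsilyloxy, C10 CH2OPMB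
Conditions: second-generation Hoveyda–Grubbs catalyst (10 mol%), toluene (1 mM), 80 °C, argon sparge
Reagents that add atoms: none
Why: Ring-closing metathesis: the catalyst loads on the allyl group and closes onto the vinyl group, and the ring size enforces the Z alkene. The lactone limits rotation about C3–C4 to two half-chairs, one of which holds C5 and O3 gauche, and the quaternary centres at C4 and C8 favour the folded chain.

Step 15
Reactants: 20 lactone-fused oxonene with C10 CH2OPMB
Product: 21 the corresponding primary alcohol (C11–OH)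
Conditions: DDQ, CH2Cl2/pH 7 buffer, 0 °C to rt
Reagents that add atoms: none
Why: Oxidative cleavage of the PMB ether through its benzylic cation; the buffer protects the tertiary allylic silyl ether.

Step 16
Reactants: 21 lactone-fused oxonene with C10 CH2OH
Product: 22 the corresponding C11 aldehyde
Conditions: Dess–Martin periodinane, NaHCO3, CH2Cl2, 0 °C to rt
Reagents that add atoms: none
Why: Mild, buffered periodinane oxidation; the α-alkoxy aldehyde is used crude so that C10 does not epimerise.

Step 17
Reactants: 22 lactone-fused oxonene C11 aldehyde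
Product: 23 (3R,4S,8R,10R)-lactone-fused (Z)-oxonene with an (E)-prop-1-enyl group on C10
Conditions: CH3CHI2, CrCl2, THF, rt
Reagents that add atoms: 1,1-diiodoethane CC(I)I
Why: Takai–Utimoto ethylidenation: the gem-dichromium reagent adds to the aldehyde and eliminates to give the E alkene. The conditions are not basic, so C10 is preserved and the lactone is tolerated.

Step 18
Reactants: 23 lactone-fused oxonene with C10 (E)-propenyl
Product: 26 3-[(2R,4R,5Z,8S,9R)-4,8-dimethyl-2-[(E)-prop-1-enyl]-4,8-bis(triethylsilyloxy)-2,3,4,7,8,9-hexahydrooxonin-9-yl]propanoic acid, via lithium hydroxy carboxylate 24 (not isolated), via bis-silylated ester 25 (not isolated)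
Conditions: LiOH·H2O, THF/H2O, rt, concentrate; then TESOTf, 2,6-lutidine, CH2Cl2, −78 to 0 °C; then K2CO3, MeOH/H2O, 0 °C
Reagents that add atoms: lithium hydroxide [Li+].[OH-]; triethylsilyl trifluoromethanesulfonate CC[Si](CC)(CC)OS(=O)(=O)C(F)(F)F
Why: Lactone saponification, exhaustive silylation and selective hydrolysis of the labile silyl ester; keeping the hydroxy acid as its salt prevents relactonisation. O4 now carries the same silyl group as O8.

Step 19
Reactants: 26 oxoninyl propanoic acid
Product: 28 (2R,4R,5Z,8S,9R)-9-(4-diazo-3-oxobutyl)-4,8-dimethyl-2-[(E)-prop-1-enyl]-4,8-bis(triethylsilyloxy)-2,3,4,7,8,9-hexahydrooxonine, via mixed carbonic anhydride 27 (not isolated)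
Conditions: i-BuOCOCl, Et3N, THF, −20 °C; then CH2N2, Et2O, 0 °C to rt
Reagents that add atoms: diazomethane C=[N+]=[N-]
Why: Acylation of diazomethane by a mixed anhydride (the first stage of an Arndt–Eistert sequence); no HCl is formed, so the silyl ethers and the allylic ether survive.

Step 20
Reactants: 28 (Z)-oxonene diazoketone
Product: 30 (1R,2S,4Z,6R,8E,10S,11R)-2,6,10-trimethyl-2,6-bis(triethylsilyloxy)-15-oxabicyclo[9.3.1]pentadeca-4,8-dien-12-one, via bicyclic oxonium ylide 29 (not isolated)
Conditions: Cu(hfacac)2 (copper bis(hexafluoroacetylacetonate), 5 mol%), CH2Cl2, reflux, slow addition of 28 (final 2 mM)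
Reagents that add atoms: none
Why: The diazoketone loses N2 to a copper carbenoid at C13, and the ring-ether lone pair on the side of the tether adds to it to give the cis-fused ylide 29, whose six-membered ring (O, C13, C14, C1, C2, C3) is the future oxane, closed by bonding of the tethered carbenoid carbon to oxygen. A symmetry-allowed [2,3] shift through a five-centre envelope (C13–O–C10–C11=C12) then forms C12–C13, breaks O–C10 and moves the alkene to C10=C11; the twelve-membered ring is closed by this three-atom ring expansion of the nine-membered ether, not by an end-to-end cyclisation. The closest known reaction type is the copper- or rhodium-carbenoid ylide formation and [2,3] rearrangement of 2-alkenyl cyclic ethers with a diazoketone chain on the other α-carbon, which expands common-ring ethers to oxygen-bridged medium rings. C13 is controlled by the 2,9-cis oxonene: tether and propenyl group lie on one face, the allyl unit migrates suprafacially on the face it occupies on oxygen, and C12 therefore ends cis to C4 on the oxane (13R); the centre is α to the ketone, so a minor trans-bridged isomer can be equilibrated with DBU. C12 is controlled by the E geometry of the propenyl group in the endo envelope, in which C11 lies under the ylide ring as the cis-oxonene requires; this gives 12S and an E C10=C11 alkene. The step needs ylide formation to win over insertion into the C3–H bond, cyclopropanation and [1,2] shift. The electrophilic carbenoid from Cu(hfacac)2, the six-membered ylide ring, the silyl protection of O4 and O8 and the high dilution are chosen to secure this.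

Step 21
Reactants: 30 bridged dienone
Product: 31 (1R,2S,4Z,6R,10S,11R)-2,6,10-trimethyl-2,6-bis(triethylsilyloxy)-15-oxabicyclo[9.3.1]pentadec-4-en-12-one
Conditions: KO2CN=NCO2K, AcOH, pyridine/MeOH, rt (portionwise, monitored)
Reagents that add atoms: none
Why: Diimide reduction by concerted syn transfer of H2: the E-disubstituted C10=C11 alkene should react faster than the Z alkene C6=C7, which is flanked by the quaternary C8 with its bulky silyloxy group. The ketone and silyl ethers are inert, and no hydrazide is present that could condense with the ketone.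

Step 22
Reactants: 31 bridged enone-free ketone
Product: 32 methyl 2-[(1R,2S,4Z,6R,10S,11R,13R)-2,6,10-trimethyl-12-oxo-2,6-bis(triethylsilyloxy)-15-oxabicyclo[9.3.1]pentadec-4-en-13-yl]acetate
Conditions: LDA, THF, −78 °C; then BrCH2CO2Me, DMPU, −78 to −40 °C
Reagents that add atoms: methyl bromoacetate COC(=O)CBr
Why: Kinetic enolate alkylation: LDA removes a C1 hydrogen and not the hindered α-alkoxy methine at C13. The lithium enolate is alkylated along the axial trajectory on the face anti to the C3–C4 bond, which sets C1 as R.

Step 23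
Reactants: 32 keto ester
Product: 34 saturated cis-fused γ-lactone (target skeleton with C15 as CH2 and O4, O8 as triethylsilyl ethers; 1R,3R,4S,8R,12S,13R,14S), via hydroxy ester 33 (not isolated)
Conditions: NaBH4, MeOH/THF, −40 to 0 °C; then PPTS (cat.), toluene, 50 °C
Reagents that add atoms: none
Why: Small-hydride reduction: NaBH4 should attack C14 axially from the face away from the axial C1 arm, giving the equatorial alcohol (14S) cis to that arm. The cis γ-hydroxy ester then lactonises under mild acid.

Step 24
Reactants: 34 saturated cis-fused lactone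
Product: 37 4,8-bis-O-triethylsilyl ether of the target, via Mannich base 35 (not isolated), via trimethylammonium iodide 36 (not isolated)
Conditions: LDA, THF, −78 °C; then CH2=NMe2+ I−, −78 °C to rt; then MeI, MeOH/CH2Cl2, rt; then aq NaHCO3, CH2Cl2, rt
Reagents that add atoms: N,N-dimethylmethyleneiminium iodide C=[N+](C)C.[I-]
Why: α-Methylenation of a lactone by Mannich reaction of its lithium enolate with Eschenmoser's salt, quaternisation and E1cB elimination. C15 is the only enolisable position and no stereocentre is touched.

Step 25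
Reactants: 37 bis-silyl ether of the target
Product: 38 CNP0146755.1, (1R,3R,4S,6Z,8R,12S,13R,14S)-3,13-epoxy-4,8-dihydroxycembra-6,15(17)-dien-16,14-olide
Conditions: HF·pyridine, pyridine, THF, 0 °C to rt
Reagents that add atoms: none
Why: Fluoride cleavage of both tertiary triethylsilyl ethers. Buffered HF·pyridine avoids base-induced conjugate addition to the methylene lactone and the strong acid that would ionise the tertiary allylic C8 alcohol.

## Compound list

1 | (R)-linalool | C=C[C@](C)(O)CCC=C(C)C | starting material
2 | (R)-triethyl[(3,7-dimethylocta-1,6-dien-3-yl)oxy]silane | C=C[C@](C)(O[Si](CC)(CC)CC)CCC=C(C)C | intermediate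
3 | (R)-4-methyl-4-(triethylsilyloxy)hex-5-enal | C=C[C@](C)(O[Si](CC)(CC)CC)CCC=O | intermediate
4 | (2R,4R)-4-methyl-2-(N-phenylaminooxy)-4-(triethylsilyloxy)hex-5-enal | O=C[C@H](ONc1ccccc1)C[C@@](C)(O[Si](CC)(CC)CC)C=C | intermediate
5 | (2R,4R)-4-methyl-2-(N-phenylaminooxy)-4-(triethylsilyloxy)hex-5-en-1-ol | OC[C@H](ONc1ccccc1)C[C@@](C)(O[Si](CC)(CC)CC)C=C | intermediate
6 | (2R,4R)-4-methyl-4-(triethylsilyloxy)hex-5-ene-1,2-diol | OC[C@H](O)C[C@@](C)(O[Si](CC)(CC)CC)C=C | intermediate
7 | (4R)-2,2-dibutyl-4-[(2R)-2-methyl-2-(triethylsilyloxy)but-3-enyl]-1,3,2-dioxastannolane | CCCC[Sn]1(CCCC)OC[C@@H](C[C@@](C)(O[Si](CC)(CC)CC)C=C)O1 | intermediate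
8 | (2R,4R)-1-(4-methoxybenzyloxy)-4-methyl-4-(triethylsilyloxy)hex-5-en-2-ol (Hx–OH) | COc1ccc(COC[C@H](O)C[C@@](C)(O[Si](CC)(CC)CC)C=C)cc1 | intermediate
9 | ethyl 2-(Hx-oxy)acetate | COc1ccc(COC[C@H](OCC(=O)OCC)C[C@@](C)(O[Si](CC)(CC)CC)C=C)cc1 | intermediate
10 | 2-(Hx-oxy)acetic acid | COc1ccc(COC[C@H](OCC(=O)O)C[C@@](C)(O[Si](CC)(CC)CC)C=C)cc1 | intermediate
11 | 2-(Hx-oxy)acetic pivalic anhydride | COc1ccc(COC[C@H](OCC(=O)OC(=O)C(C)(C)C)C[C@@](C)(O[Si](CC)(CC)CC)C=C)cc1 | intermediate
12 | (S)-4-benzyl-3-[2-(Hx-oxy)acetyl]oxazolidin-2-one | COc1ccc(COC[C@H](OCC(=O)N2[C@@H](Cc3ccccc3)COC2=O)C[C@@](C)(O[Si](CC)(CC)CC)C=C)cc1 | intermediate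
13 | (S)-4-benzyl-3-[(R)-2-(Hx-oxy)pent-4-enoyl]oxazolidin-2-one | COc1ccc(COC[C@H](O[C@H](CC=C)C(=O)N2[C@@H](Cc3ccccc3)COC2=O)C[C@@](C)(O[Si](CC)(CC)CC)C=C)cc1 | intermediate
14 | (S)-4-benzyl-3-[(R)-5-(9-borabicyclo[3.3.1]nonan-9-yl)-2-(Hx-oxy)pentanoyl]oxazolidin-2-one | COc1ccc(COC[C@H](O[C@H](CCCB4C5CCCC4CCC5)C(=O)N2[C@@H](Cc3ccccc3)COC2=O)C[C@@](C)(O[Si](CC)(CC)CC)C=C)cc1 | intermediate
15 | (S)-4-benzyl-3-[(R)-5-hydroxy-2-(Hx-oxy)pentanoyl]oxazolidin-2-one | COc1ccc(COC[C@H](O[C@H](CCCO)C(=O)N2[C@@H](Cc3ccccc3)COC2=O)C[C@@](C)(O[Si](CC)(CC)CC)C=C)cc1 | intermediate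
16 | (R)-3-(Hx-oxy)tetrahydro-2H-pyran-2-one | COc1ccc(COC[C@H](O[C@@H]2CCCOC2=O)C[C@@](C)(O[Si](CC)(CC)CC)C=C)cc1 | intermediate
17 | (3R)-2-allyl-3-(Hx-oxy)tetrahydro-2H-pyran-2-ol (anomer mixture) | COc1ccc(COC[C@H](O[C@@H]2CCCOC2(O)CC=C)C[C@@](C)(O[Si](CC)(CC)CC)C=C)cc1 | intermediate
18 | (4R,5S)-5-methyl-4-(Hx-oxy)oct-7-ene-1,5-diol | COc1ccc(COC[C@H](O[C@H](CCCO)[C@@](C)(O)CC=C)C[C@@](C)(O[Si](CC)(CC)CC)C=C)cc1 | intermediate
19 | (5R,6S)-6-allyl-6-methyl-5-(Hx-oxy)tetrahydro-2H-pyran-2-one | COc1ccc(COC[C@H](O[C@@H]2CCC(=O)O[C@@]2(C)CC=C)C[C@@](C)(O[Si](CC)(CC)CC)C=C)cc1 | intermediate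
20 | (3R,4S,8R,10R)-lactone-fused (Z)-oxonene, C10 CH2OPMB, C8 OTES | COc1ccc(COC[C@H]2C[C@@](C)(O[Si](CC)(CC)CC)/C=C\C[C@]3(C)OC(=O)CC[C@H]3O2)cc1 | intermediate
21 | (3R,4S,8R,10R)-lactone-fused (Z)-oxonene, C10 CH2OH | OC[C@H]1C[C@@](C)(O[Si](CC)(CC)CC)/C=C\C[C@]2(C)OC(=O)CC[C@H]2O1 | intermediate
22 | (3R,4S,8R,10R)-lactone-fused (Z)-oxonene, C10 CHO | O=C[C@H]1C[C@@](C)(O[Si](CC)(CC)CC)/C=C\C[C@]2(C)OC(=O)CC[C@H]2O1 | intermediate
23 | (3R,4S,8R,10R)-lactone-fused (Z)-oxonene, C10 (E)-prop-1-enyl | C/C=C/[C@H]1C[C@@](C)(O[Si](CC)(CC)CC)/C=C\C[C@]2(C)OC(=O)CC[C@H]2O1 | intermediate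
24 | lithium 3-[(2R,4R,5Z,8S,9R)-8-hydroxy-4,8-dimethyl-2-[(E)-prop-1-enyl]-4-(triethylsilyloxy)-2,3,4,7,8,9-hexahydrooxonin-9-yl]propanoate | [Li+].[O-]C(=O)CC[C@H]1O[C@@H](/C=C/C)C[C@@](C)(O[Si](CC)(CC)CC)/C=C\C[C@]1(C)O | intermediate
25 | triethylsilyl ester of acid 26 | CC[Si](CC)(CC)OC(=O)CC[C@H]1O[C@@H](/C=C/C)C[C@@](C)(O[Si](CC)(CC)CC)/C=C\C[C@]1(C)O[Si](CC)(CC)CC | intermediate
26 | 3-[(2R,4R,5Z,8S,9R)-4,8-dimethyl-2-[(E)-prop-1-enyl]-4,8-bis(triethylsilyloxy)-2,3,4,7,8,9-hexahydrooxonin-9-yl]propanoic acid | OC(=O)CC[C@H]1O[C@@H](/C=C/C)C[C@@](C)(O[Si](CC)(CC)CC)/C=C\C[C@]1(C)O[Si](CC)(CC)CC | intermediate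
27 | isobutyl carbonic anhydride of acid 26 | CC(C)COC(=O)OC(=O)CC[C@H]1O[C@@H](/C=C/C)C[C@@](C)(O[Si](CC)(CC)CC)/C=C\C[C@]1(C)O[Si](CC)(CC)CC | intermediate
28 | (2R,4R,5Z,8S,9R)-9-(4-diazo-3-oxobutyl)-4,8-dimethyl-2-[(E)-prop-1-enyl]-4,8-bis(triethylsilyloxy)-2,3,4,7,8,9-hexahydrooxonine | [N-]=[N+]=CC(=O)CC[C@H]1O[C@@H](/C=C/C)C[C@@](C)(O[Si](CC)(CC)CC)/C=C\C[C@]1(C)O[Si](CC)(CC)CC | intermediate
29 | bicyclic oxonium ylide (enolate carbon C13 bonded to the oxonane oxygen; six-membered ring O–C13–C14–C1–C2–C3) | [O-]C1=C[O+]2[C@@H](/C=C/C)C[C@@](C)(O[Si](CC)(CC)CC)/C=C\C[C@](C)(O[Si](CC)(CC)CC)[C@H]2CC1 | intermediate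
30 | (1R,2S,4Z,6R,8E,10S,11R)-2,6,10-trimethyl-2,6-bis(triethylsilyloxy)-15-oxabicyclo[9.3.1]pentadeca-4,8-dien-12-one | O=C1[C@@H]2O[C@H](CC1)[C@@](C)(O[Si](CC)(CC)CC)C/C=C\[C@](C)(O[Si](CC)(CC)CC)C/C=C/[C@@H]2C | intermediate
31 | (1R,2S,4Z,6R,10S,11R)-2,6,10-trimethyl-2,6-bis(triethylsilyloxy)-15-oxabicyclo[9.3.1]pentadec-4-en-12-one | O=C1[C@@H]2O[C@H](CC1)[C@@](C)(O[Si](CC)(CC)CC)C/C=C\[C@](C)(O[Si](CC)(CC)CC)CCC[C@@H]2C | intermediate
32 | methyl 2-[(1R,2S,4Z,6R,10S,11R,13R)-2,6,10-trimethyl-12-oxo-2,6-bis(triethylsilyloxy)-15-oxabicyclo[9.3.1]pentadec-4-en-13-yl]acetate | O=C1[C@@H]2O[C@H](C[C@@H]1CC(=O)OC)[C@@](C)(O[Si](CC)(CC)CC)C/C=C\[C@](C)(O[Si](CC)(CC)CC)CCC[C@@H]2C | intermediate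
33 | methyl 2-[(1R,2S,4Z,6R,10S,11R,12S,13R)-12-hydroxy-2,6,10-trimethyl-2,6-bis(triethylsilyloxy)-15-oxabicyclo[9.3.1]pentadec-4-en-13-yl]acetate | O[C@@H]1[C@@H]2O[C@H](C[C@@H]1CC(=O)OC)[C@@](C)(O[Si](CC)(CC)CC)C/C=C\[C@](C)(O[Si](CC)(CC)CC)CCC[C@@H]2C | intermediate
34 | saturated cis-fused γ-lactone (target with C15 as CH2, O4 and O8 as triethylsilyl ethers; 1R,3R,4S,8R,12S,13R,14S) | C1C(=O)O[C@@H]2[C@@H]3O[C@H](C[C@H]12)[C@@](C)(O[Si](CC)(CC)CC)C/C=C\[C@](C)(O[Si](CC)(CC)CC)CCC[C@@H]3C | intermediate
35 | C15-(dimethylaminomethyl) derivative of 34 (C15 epimers) | CN(C)CC1C(=O)O[C@@H]2[C@@H]3O[C@H](C[C@H]12)[C@@](C)(O[Si](CC)(CC)CC)C/C=C\[C@](C)(O[Si](CC)(CC)CC)CCC[C@@H]3C | intermediate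
36 | C15-(trimethylammoniomethyl) derivative of 34, iodide | [I-].C[N+](C)(C)CC1C(=O)O[C@@H]2[C@@H]3O[C@H](C[C@H]12)[C@@](C)(O[Si](CC)(CC)CC)C/C=C\[C@](C)(O[Si](CC)(CC)CC)CCC[C@@H]3C | intermediate
37 | 4,8-bis-O-triethylsilyl ether of the target | C=C1C(=O)O[C@@H]2[C@@H]3O[C@H](C[C@H]12)[C@@](C)(O[Si](CC)(CC)CC)C/C=C\[C@](C)(O[Si](CC)(CC)CC)CCC[C@@H]3C | intermediate
38 | CNP0146755.1, (1R,3R,4S,6Z,8R,12S,13R,14S)-3,13-epoxy-4,8-dihydroxycembra-6,15(17)-dien-16,14-olide | C=C1C(=O)O[C@@H]2[C@@H]3O[C@H](C[C@H]12)[C@@](C)(O)C/C=C\[C@](C)(O)CCC[C@@H]3C | target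

## Step count and least certain steps

Total step count: 25. Longest linear sequence: 25 steps from (R)-linalool (1); the route is fully linear.

**Step 20 (key step).** The most likely failure is rearrangement of the ylide through the exo envelope or by a [1,2] shift, so that C12 forms with the wrong configuration. The nine-to-twelve expansion holds the allyl unit in a looser transition state than in the smaller rings where the reaction is established. Insertion of the carbenoid into the C3–H bond is the second concern.

**Step 14 (ring-closing metathesis).** The most likely failure is oligomerisation outrunning ring closure. The catalyst must close a nine-membered ring onto a vinyl group that sits on a quaternary carbon with a bulky silyloxy group. The fallback sets out from 19. HF·pyridine would remove the C8 silyl group to give the free tertiary allylic alcohol F1. Metathesis of F1 would benefit from the known accelerating effect of a free allylic hydroxyl on the neighbouring vinyl group and give F2. Re-silylation with TESOTf and 2,6-lutidine returns to 20.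

**Step 21 (diimide reduction).** The most likely failure is loss of chemoselectivity, with partial reduction of C6=C7. Both alkenes are disubstituted and are told apart only by their steric environment. The fallback sets out from 30. NaBH4 would reduce the ketone to alcohol F3. Hydrogenation with [Ir(cod)(PCy3)(py)]PF6 in CH2Cl2 would then be directed by the C14 hydroxyl to the nearby C10=C11 alkene, while C6=C7 has only silyl ethers near it, giving F4. Dess–Martin oxidation returns to 31.

**Step 23 (ketone reduction).** The most likely failure is poor facial selectivity of hydride delivery if the oxane does not adopt the chair with the bridge diequatorial. The C14 alcohol would then be trans to the C1 arm and would not lactonise. The fallback sets out from 32. The C14-epimeric hydroxy ester F5 would be saponified with LiOH to hydroxy acid F6. An intramolecular Mitsunobu reaction (PPh3, DIAD) would close the lactone with inversion at C14 and return to 34.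

## Further compounds

F1 | step 14 | C8-desilylated diene lactone (19 with free C8 hydroxyl) | COc1ccc(COC[C@H](O[C@@H]2CCC(=O)O[C@@]2(C)CC=C)C[C@@](C)(O)C=C)cc1
F2 | step 14 | lactone-fused (Z)-oxonene with free C8 hydroxyl (20 without the silyl group) | COc1ccc(COC[C@H]2C[C@@](C)(O)/C=C\C[C@]3(C)OC(=O)CC[C@H]3O2)cc1
F3 | step 21 | C14 alcohol from 30 (C14 epimers) | OC1[C@@H]2O[C@H](CC1)[C@@](C)(O[Si](CC)(CC)CC)C/C=C\[C@](C)(O[Si](CC)(CC)CC)C/C=C/[C@@H]2C
F4 | step 21 | C10,C11-saturated C14 alcohol (C14 epimers) | OC1[C@@H]2O[C@H](CC1)[C@@](C)(O[Si](CC)(CC)CC)C/C=C\[C@](C)(O[Si](CC)(CC)CC)CCC[C@@H]2C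
F5 | step 23 | C14 epimer of hydroxy ester 33 (12R in bicyclic numbering) | O[C@H]1[C@@H]2O[C@H](C[C@@H]1CC(=O)OC)[C@@](C)(O[Si](CC)(CC)CC)C/C=C\[C@](C)(O[Si](CC)(CC)CC)CCC[C@@H]2C
F6 | step 23 | hydroxy acid from F5 | O[C@H]1[C@@H]2O[C@H](C[C@@H]1CC(=O)O)[C@@](C)(O[Si](CC)(CC)CC)C/C=C\[C@](C)(O[Si](CC)(CC)CC)CCC[C@@H]2C
A1 | alternative 1 | trans-4-hydroxy-5-alkylcyclopent-2-enone | O=C1C=C[C@H](O)[C@H]1[C@@H](C)CCC[C@@](C)(O)C#C
A2 | alternative 1 | 2-furylcarbinol precursor (carbinol centre undefined) | OC(c1ccco1)[C@@H](C)CCC[C@@](C)(O)C#C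
A3 | alternative 2 | fourteen-membered propargylic alcohol with C1 isopropenyl | C=C(C)[C@H]1C[C@H]2OC(C)(C)O[C@@]2(C)C/C=C\[C@](C)(O[Si](CC)(CC)CC)CCCC#C[C@H]1O
A4 | alternative 2 | seventeen-membered allyl propargyl ether | C/C1=C\C[C@H]2OC(C)(C)O[C@@]2(C)C/C=C\[C@](C)(O[Si](CC)(CC)CC)CCCC#CCOC1
A5 | alternative 3 | cis-fused γ-lactone on the oxane | C1C(=O)O[C@@H]2[C@@H]([C@@H](C)CCC[C@@](C)(O)C#C[Si](C(C)C)(C(C)C)C(C)C)O[C@H](C[C@H]12)[C@]1(C)COC(C)(C)O1
A6 | alternative 3 | cis-2,6-disubstituted 3,6-dihydro-2H-pyran with C14=C1 alkene | C1=C[C@@H]([C@@H](C)CCC[C@@](C)(O)C#C[Si](C(C)C)(C(C)C)C(C)C)O[C@H](C1)[C@]1(C)COC(C)(C)O1
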